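Readings and results are simulated from invented constants; scatter was added.

If the noon flask stops changing by 30.0 s, something has stopped it, and two of us at this board disagree on what.

| setting | noon | dawn | midnight | cedar | larch | birch |
|---|---|---|---|---|---|---|
| L | 1 M | 1 M | 1 M | 1.0 M | 1.0 M | 1.0 M |
| G | 0.44 M | 0.93 M | 1.8 M | 0.500 M | 0.800 M | 2.00 M |
| remark | run made earlier | run made earlier | run made earlier |  |  |  |
| time |  |  |  | 2.5 min | 2.5 min | 2.5 min |

| run | time / s | D / % | L / % |
|---|---|---|---|
| noon | 10.0 | 5.4 | 93.7 |
| noon | 15.0 | 6.3 | 93.3 |
| noon | 30.0 | 6.6 | 92.7 |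
| noon | 80.0 | 6.4 | 92.4 |
| dawn | 10.0 | 12.2 | 87.1 |
| dawn | 25.0 | 12.7 | 84.8 |
| dawn | 50.0 | 13.7 | 86.3 |
| dawn | 80.0 | 14.1 | 85.8 |
| midnight | 10.0 | 20.8 | 77.8 |
| midnight | 15.0 | 22.4 | 75.6 |
| midnight | 30.0 | 23.5 | 74.8 |
| midnight | 80.0 | 23.4 | 74.0 |

(standard deviation of a reading: 0.5 percentage points)



* D at the end, in percent of the L charged, for each flask in turn (cedar, larch, birch)

My colleague reads the stop as a balance between L, G and D: “The readings level off within about 30 s, so a 2.5 min flask should sit at equilibrium.” Hers is the forecast, 7.7 % for cedar, 11.9 % for larch and 25.6 % for birch.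

I read the stop differently: G is being used up, partly on L and partly elsewhere. So I carry the catch, the moles of D formed per mole of G charged, which chemists would call a selectivity. It is a running total: it starts from nothing and tells what part of the G charged has so far ended up in D, so it is an average over the run and not a comparison at one moment.

The last dawn reading gives a catch of 0.152, and the last noon reading gives 0.145. Held fixed, the dawn catch makes D a straight line in the G charged, so my own reckoning is 7.58 % for cedar, 12.1 % for larch and 30.3 % for birch.

She objects that midnight reads lower than dawn, at 0.130, a gap beyond the scatter. I grant it: L at midnight stands at 74.0 %, less than the 85.8 % at dawn, and the share of G that L takes should drift as L thins. My single number carries no such drift, but I keep it, and the two of us part at birch.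

The flasks give 7.67 % for cedar, 11.8 % for larch and 25.7 % for birch, so the forecast holds within its margin.

    L + G → X + D (k = 0.0330 /M/s)
    D + G → X + E (k = 0.0170 /M/s)
    G → Q (k = 0.170 /s)

My line stays close in cedar and larch but overshoots birch by 4.6 percentage points, where the catch reads 0.129 against 0.153 in cedar. In cedar at 0.0572 min, the step from G to Q uses G 5.4 times as fast as the step from L and G to X and D, which gives that exchange a share of 0.156 of the G these two steps use at that moment. By 2.50 min, G in cedar stands at 0 % of its own charge.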